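With the side chain numbered from the benzylic carbon (C1) to C17, everything rests on cutting C7–C8, next to the 8Z-alkene. The oxygen on C12 sits five bonds from C8 (a (Z)-alk-4-en-1-ol motif). O, C8, C9, C10, C11 and C12 can therefore be folded into a 3,4-dihydro-2H-pyran ring whose enol ether double bond is C8=C9, held cis. A nickel-catalysed Kumada-type ring-opening coupling (Wenkert reaction) with the 7-arylheptyl Grignard reagent exchanges the vinylic C8–O bond for C8–C7 with retention. One operation joins both halves, delivers the Z-alkene and frees the C12 carbinol. The precursor is (S)-2-[(Z)-pent-2-enyl]-3,4-dihydro-2H-pyran, made from (R)-epichlorohydrin.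

Key step: step 6

Remark: C12 of the target is read as S from the SMILES (O > C13 > C11 > H). The C–O bond at this centre comes from 8 and is never broken in the route.

Step 1
Reactants: 1 5-bromoresorcinol (5-bromobenzene-1,3-diol)
Product: 2 1-bromo-3,5-bis(methoxymethoxy)benzene
Conditions: NaH (2.4 equiv), MOMCl (2.4 equiv), DMF, 0 °C → rt
Reagents that add atoms: chloromethyl methyl ether (MOMCl), COCCl
Why: Williamson-type O-alkylation of both phenoxides should install MOM acetals, which withstand Grignard and nickel chemistry and leave under mild acid at the end.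

Step 2
Reactants: 2 1-bromo-3,5-bis(methoxymethoxy)benzene; 3 1,7-dibromoheptane
Product: 5 1-(7-bromoheptyl)-3,5-bis(methoxymethoxy)benzene, via aryl Grignard reagent 4 (not isolated)
Conditions: 2, Mg, THF, reflux; then added to 3 (3 equiv), Li2CuCl4 (3 mol%), THF, 0 °C → rt
Reagents that add atoms: none
Why: Copper-catalysed cross-coupling of an aryl Grignard reagent with a primary alkyl bromide (Kochi coupling), in which the excess of the symmetrical dibromide should hold back double arylation.

Step 3
Reactants: 6 ethyllithium; 7 acetylene; 8 (R)-epichlorohydrin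
Product: 11 (2R,4Z)-1-chlorohept-4-en-2-ol, via diethylcuprate 9 (not isolated), via dibutenylcuprate 10 (not isolated)
Conditions: 6 (2 equiv), CuBr·SMe2 (1 equiv), Et2O, −35 °C; 7 (2 equiv), −50 → −25 °C; 8 (0.9 equiv), −40 → −20 °C; aq. NH4Cl
Reagents that add atoms: none
Why: Normant syn-carbocupration of acetylene sets the 14Z-alkene stereospecifically, and the alkenyl cuprate should open the epoxide by SN2 attack at its unsubstituted carbon faster than it displaces chloride, so the stereocentre of 8 is carried over untouched.

Step 4
Reactants: 11 (2R,4Z)-1-chlorohept-4-en-2-ol; 12 1-(trimethylsilyl)propyne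
Product: 16 (5S,7Z)-dec-7-en-1-yn-5-ol, via lithiated silylpropyne 13 (not isolated), via epoxide 14 (not isolated), via silyl alkynol 15 (not isolated)
Conditions: 11, NaH (1.1 equiv), THF, 0 °C → rt; solution added to 13 (from 12 and n-BuLi, 1.5 equiv each, THF, −78 → −20 °C), DMPU, −78 °C → rt; then MeOH, K2CO3 (cat.), rt
Reagents that add atoms: none
Why: Williamson-type closure of the sodium alkoxide gives the terminal epoxide without touching the C–O bond at the stereocentre, the propargylic carbanion opens it by SN2 attack at the unsubstituted carbon, and methoxide then cleaves the alkynyl C–Si bond (protodesilylation), so the centre is unchanged in space and becomes S only through a change in CIP ranking.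

Step 5
Reactants: 16 (5S,7Z)-dec-7-en-1-yn-5-ol
Product: 17 (S)-2-[(Z)-pent-2-enyl]-3,4-dihydro-2H-pyran
Conditions: [Rh(cod)Cl]2 (2.5 mol%), P(4-FC6H4)3 (50 mol%), DMF, 85 °C
Reagents that add atoms: none
Why: Isomerisation of the terminal alkyne to a rhodium vinylidene makes C8 electrophilic, so the C12 hydroxyl should add in the 6-endo-dig (anti-Markovnikov) sense and protodemetallation should give the cyclic enol ether (alkynol endo-cycloisomerisation), with C12 and the internal Z-alkene as spectators.

Step 6
Reactants: 5 1-(7-bromoheptyl)-3,5-bis(methoxymethoxy)benzene; 17 (S)-2-[(Z)-pent-2-enyl]-3,4-dihydro-2H-pyran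
Product: 19 (3Z,6S,9Z)-17-[3,5-bis(methoxymethoxy)phenyl]heptadeca-3,9-dien-6-ol, via alkyl Grignard reagent 18 (not isolated)
Conditions: 5 (1.4 equiv), Mg, THF, 45 °C; then 17, NiCl2(dppp) (5 mol%; dppp = 1,3-bis(diphenylphosphino)propane), PhMe–THF, 75 °C; aq. NH4Cl
Reagents that add atoms: none
Why: The Grignard reagent reduces NiCl2(dppp) to a zerovalent nickel species which, helped by magnesium coordination to the ring oxygen, inserts into the vinylic C8–O bond of 17 with retention, after which transmetallation with 18 and reductive elimination, also with retention, form C7–C8 and release the magnesium alkoxide of 19. The closest known reaction type is the nickel-catalysed Kumada-type coupling of Grignard reagents with cyclic enol ethers (Wenkert reaction), known for 3,4-dihydro-2H-pyran itself, primary alkylmagnesium halides included, as a route to (Z)-alk-4-en-1-ols. No ring is closed; the six-membered ring is opened, and because it holds O and C10 cis on C8=C9, the incoming C7 ends up cis to C10, which fixes the 8Z geometry. No stereocentre is created, and C12 stays S because its own C–O bond is not touched. The step needs insertion into the C(sp2)–O bond rather than the secondary C(sp3)–O bond or the aryl–O bonds of the MOM ethers, which the far easier activation of an enol ether by a phosphine-ligated nickel catalyst secures, and it needs coupling to outrun β-hydride elimination, which the chelating dppp ligand favours by enforcing a cis arrangement of the two carbon ligands. The isolated 14Z-alkene carries no leaving group and should remain a spectator.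

Step 7
Reactants: 19 (3Z,6S,9Z)-17-[3,5-bis(methoxymethoxy)phenyl]heptadeca-3,9-dien-6-ol
Product: 20 5-[(8Z,12S,14Z)-12-hydroxyheptadeca-8,14-dienyl]benzene-1,3-diol
Conditions: HCl (0.5 M), MeOH, 45 °C
Reagents that add atoms: none
Why: Acid-catalysed acetal exchange with methanol should remove both MOM groups as dimethoxymethane under conditions too mild to ionise the secondary alcohol or to move either Z-alkene.

Compound list
1 | 5-bromoresorcinol (5-bromobenzene-1,3-diol) | Oc1cc(O)cc(Br)c1 | starting material
2 | 1-bromo-3,5-bis(methoxymethoxy)benzene | COCOc1cc(Br)cc(OCOC)c1 | intermediate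
3 | 1,7-dibromoheptane | BrCCCCCCCBr | starting material
4 | 3,5-bis(methoxymethoxy)phenylmagnesium bromide | COCOc1cc([Mg]Br)cc(OCOC)c1 | intermediate
5 | 1-(7-bromoheptyl)-3,5-bis(methoxymethoxy)benzene | COCOc1cc(CCCCCCCBr)cc(OCOC)c1 | intermediate
6 | ethyllithium | [Li]CC | starting material
7 | acetylene | C#C | starting material
8 | (R)-epichlorohydrin | ClC[C@H]1CO1 | starting material
9 | lithium diethylcuprate | [Li+].CC[Cu-]CC | intermediate
10 | lithium bis[(Z)-but-1-enyl]cuprate | [Li+].CC/C=C\[Cu-]/C=C\CC | intermediate
11 | (2R,4Z)-1-chlorohept-4-en-2-ol | ClC[C@H](O)C/C=C\CC | intermediate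
12 | 1-(trimethylsilyl)propyne | CC#C[Si](C)(C)C | starting material
13 | 3-(trimethylsilyl)prop-2-ynyllithium | [Li]CC#C[Si](C)(C)C | intermediate
14 | (R)-2-[(Z)-pent-2-enyl]oxirane | CC/C=C\C[C@@H]1CO1 | intermediate
15 | (5S,7Z)-1-(trimethylsilyl)dec-7-en-1-yn-5-ol | CC/C=C\C[C@@H](O)CCC#C[Si](C)(C)C | intermediate
16 | (5S,7Z)-dec-7-en-1-yn-5-ol | CC/C=C\C[C@@H](O)CCC#C | intermediate
17 | (S)-2-[(Z)-pent-2-enyl]-3,4-dihydro-2H-pyran | CC/C=C\C[C@@H]1CCC=CO1 | intermediate
18 | 7-[3,5-bis(methoxymethoxy)phenyl]heptylmagnesium bromide | COCOc1cc(CCCCCCC[Mg]Br)cc(OCOC)c1 | intermediate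
19 | (3Z,6S,9Z)-17-[3,5-bis(methoxymethoxy)phenyl]heptadeca-3,9-dien-6-ol | CC/C=C\C[C@@H](O)CC/C=C\CCCCCCCc1cc(OCOC)cc(OCOC)c1 | intermediate
20 | 5-[(8Z,12S,14Z)-12-hydroxyheptadeca-8,14-dienyl]benzene-1,3-diol | CC/C=C\C[C@@H](O)CC/C=C\CCCCCCCc1cc(O)cc(O)c1 | target

Total step count: 7. Longest linear sequence: 5 steps (steps 3, 4, 5, 6, 7).

Steps most likely to fail

Step 6. β-Hydride elimination in the alkylnickel intermediate may outrun reductive elimination. The enol ether would then merely be reduced and the Grignard reagent lost. Nickel hydrides formed this way may also shift or scramble the two alkenes. The fallback sets out from alkynol 16 and bromide 5 and comes back to the route at 19. Compound 16 is deprotonated twice (n-BuLi, 2.1 equiv, THF–DMPU, −78 → 0 °C). The acetylide terminus is then alkylated with 5 (NaI cat., 0 °C → rt). This forms the same C7–C8 bond by SN2 and should give (3Z,6S)-17-[3,5-bis(methoxymethoxy)phenyl]heptadec-3-en-9-yn-6-ol F1. Lindlar-type semihydrogenation of the alkyne (H2, Pd/CaCO3 poisoned with Pb(OAc)2, quinoline, EtOAc, rt) should then give 19.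

Step 5. Exo-cyclisation or alkyne oligomerisation may compete with vinylidene formation, and the acid-sensitive enol ether may hydrolyse during isolation. The fallback sets out from epoxide 14, which is distilled after the NaH closure of 11, and comes back at 17.
- Copper-catalysed opening with commercial (1,3-dioxan-2-ylethyl)magnesium bromide (CuI 10 mol%, THF, −30 → 0 °C) should give (4S,6Z)-1-(1,3-dioxan-2-yl)non-6-en-4-ol F2.
- Acetal exchange (camphorsulfonic acid cat., MeOH, reflux) should close it to (6S)-2-methoxy-6-[(Z)-pent-2-enyl]tetrahydro-2H-pyran F3 as a mixture of anomers.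
- Silyl triflate-induced elimination of the acetal (TMSOTf, i-Pr2NEt, CH2Cl2, −20 °C → rt) should give 17.

Step 3. Three things may go wrong.
- A second insertion of acetylene may occur.
- The chloro alkoxide may close early and suffer a second cuprate attack.
- The cuprate may partly attack the chlorine-bearing carbon, which would erode enantiopurity.

The fallback sets out from 8 and comes back at 11. Yamaguchi–Hirao alkynylation (but-1-yne, n-BuLi, BF3·OEt2, THF, −78 °C) should open the epoxide at its unsubstituted carbon to give (R)-1-chlorohept-4-yn-2-ol F4. Lindlar-type semihydrogenation (H2, Pd/CaCO3 poisoned with Pb(OAc)2, quinoline, hexane–EtOAc, rt) should then give 11.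

Further compounds
F1 | step 6 | (3Z,6S)-17-[3,5-bis(methoxymethoxy)phenyl]heptadec-3-en-9-yn-6-ol | CC/C=C\C[C@@H](O)CCC#CCCCCCCCc1cc(OCOC)cc(OCOC)c1
F2 | step 5 | (4S,6Z)-1-(1,3-dioxan-2-yl)non-6-en-4-ol | CC/C=C\C[C@@H](O)CCCC1OCCCO1
F3 | step 5 | (6S)-2-methoxy-6-[(Z)-pent-2-enyl]tetrahydro-2H-pyran (both anomers) | CC/C=C\C[C@@H]1CCCC(OC)O1
F4 | step 3 | (R)-1-chlorohept-4-yn-2-ol | ClC[C@H](O)CC#CCC
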